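**Strategy.** The lower flavan is disconnected at C4–C4a and O1–C8a: its benzo ring becomes 3,5-bis(benzyloxy)-4-methylbenzyne and the pyran atoms come from a cinnamaldehyde, whose carbonyl oxygen becomes O1. The step exploits that C4a and C8a are adjacent ring carbons with the C5 oxygen beside C4a and only hydrogen on C8, so the aryne is polarised. One operation ([2+2], ring opening, oxa-6π closure) gives the 6-methylflav-3-ene from a silyl triflate and an enal. Copper-catalysed kinetic-resolution borylation then sets C2/C3. The upper fisetinidol unit is joined last as a flavan-3,4-diol at the only free nucleophilic carbon, C8, and hydrogenolysis ends the route.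

Key step: step 7

Remark on numbering: flavan numbering (O1, C2, C3, C4, C4a, C5 to C8, C8a) is used for both units; the lower unit is the 6-methylcatechin half, the upper unit the fisetinidol half.

Assumption: CuCl/(R,R)-Ph-BPE is taken to borylate the (S)-configured 2-aryl-2H-chromene faster; if the opposite sense is found, the ligand enantiomers of steps 8 and 11 are exchanged.

**Route**

Step 1
Reactants: 1 2,4-dihydroxy-3-methylbenzaldehyde
Product: 2 2,4-bis(benzyloxy)-3-methylbenzaldehyde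
Conditions: BnBr, K2CO3, DMF, 60 °C
Reagents that add atoms: benzyl bromide, BrCc1ccccc1
Why: Williamson etherification of both phenols, with warming to reach the chelated, methyl-flanked 2-OH; no stereocentre is involved.

Step 2
Reactants: 2 2,4-bis(benzyloxy)-3-methylbenzaldehyde
Product: 4 2,4-bis(benzyloxy)-3-methylphenol, via aryl formate 3 (not isolated)
Conditions: mCPBA, CH2Cl2, 0 °C to rt; then K2CO3, MeOH, rt
Reagents that add atoms: mCPBA, O=C(OO)c1cccc(Cl)c1
Why: Dakin-type Baeyer–Villiger oxidation, in which the electron-rich 2,4-dialkoxyaryl group should migrate in preference to hydrogen, followed by methanolysis of the formate.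

Step 3
Reactants: 4 2,4-bis(benzyloxy)-3-methylphenol
Product: 5 2,4-bis(benzyloxy)-3-methylphenyl N-isopropylcarbamate
Conditions: i-PrNCO, Et3N (cat.), CH2Cl2, rt
Reagents that add atoms: isopropyl isocyanate, CC(C)N=C=O
Why: Base-catalysed addition of the phenol to the isocyanate installs a strong ortho-directing group that can later be removed under mild base.

Step 4
Reactants: 5 2,4-bis(benzyloxy)-3-methylphenyl N-isopropylcarbamate
Product: 8 2,4-bis(benzyloxy)-3-methyl-6-(trimethylsilyl)phenyl N-isopropylcarbamate, via N-silyl carbamate 6 (not isolated), via bis-silyl carbamate 7 (not isolated)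
Conditions: TMSOTf, TMEDA, Et2O, 0 °C to rt; n-BuLi, TMEDA, −78 °C; TMSCl, −78 °C to rt; aq. NaHSO4 work-up
Reagents that add atoms: chlorotrimethylsilane, C[Si](C)(C)Cl
Why: Directed ortho-metalation: in situ N-silylation masks the N–H, the carbamate directs lithiation to its only free ortho position (C6), TMSCl traps the aryllithium and the N–Si bond is hydrolysed on work-up.

Step 5
Reactants: 8 2,4-bis(benzyloxy)-3-methyl-6-(trimethylsilyl)phenyl N-isopropylcarbamate
Product: 10 2,4-bis(benzyloxy)-3-methyl-6-(trimethylsilyl)phenyl trifluoromethanesulfonate, via amidinium phenoxide 9 (not isolated)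
Conditions: DBU, Et2NH, MeCN, 40 °C; then PhNTf2, rt
Reagents that add atoms: N-phenylbis(trifluoromethanesulfonimide), O=S(=O)(N(c1ccccc1)S(=O)(=O)C(F)(F)F)C(F)(F)F
Why: DBU-induced E1cB loss of isopropyl isocyanate (scavenged by Et2NH) frees the phenoxide, which is triflated in the same pot to the o-silylaryl triflate.

Step 6
Reactants: 11 3,4-bis(benzyloxy)benzaldehyde; 12 (triphenylphosphoranylidene)acetaldehyde
Product: 13 (E)-3-[3,4-bis(benzyloxy)phenyl]prop-2-enal
Conditions: toluene, 80 °C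
Reagents that add atoms: none
Why: Wittig olefination with the stabilised formyl ylide should give the (E)-enal, the ylide being kept limiting to avoid a second homologation.

Step 7
Reactants: 10 2,4-bis(benzyloxy)-3-methyl-6-(trimethylsilyl)phenyl trifluoromethanesulfonate; 13 (E)-3-[3,4-bis(benzyloxy)phenyl]prop-2-enal
Product: 17 5,7-bis(benzyloxy)-2-[3,4-bis(benzyloxy)phenyl]-6-methyl-2H-chromene (racemate), via aryne 14 (not isolated), via benzoxete 15 (not isolated), via o-quinone methide 16 (not isolated)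
Conditions: CsF, MeCN, 50 °C, 10 added slowly to excess 13
Reagents that add atoms: none
Why: Fluoride-induced 1,2-elimination of 10 gives aryne 14, the carbonyl oxygen of 13 adds to the aryne carbon remote from the flanking benzyloxy group (future C8a, next to C8–H), and the aryl anion developing beside that benzyloxy group (future C4a) closes on the carbonyl carbon, a formal [2+2] giving benzoxete 15. Retro-4π opening of 15 gives o-quinone methide 16, and a thermal oxa-6π electrocyclisation closes the pyran ring through O1–C2 and restores aromaticity. The closest known reaction type is the fluoride-mediated annulation of arynes with α,β-unsaturated aldehydes to 2H-chromenes. The four-membered ring closes by a stepwise polar [2+2] across the in-plane aryne π bond, and the six-membered ring closes by disrotatory 6π electrocyclisation. The new stereocentre C2 has no controlling element and forms as a racemate, which step 8 resolves. The step needs regioselectivity across the triple bond, secured by the inductively withdrawing C3 benzyloxy group of the aryne, and chemoselectivity against capture of 16 by a second aryne, secured by excess enal and slow aryne release.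

Step 8
Reactants: 17 5,7-bis(benzyloxy)-2-[3,4-bis(benzyloxy)phenyl]-6-methyl-2H-chromene (racemate)
Product: 19 (2R,3S)-5,7-bis(benzyloxy)-2-[3,4-bis(benzyloxy)phenyl]-6-methylchroman-3-ol (2,3-trans), via boronate 18 (not isolated)
Conditions: CuCl (cat.), (R,R)-Ph-BPE (cat.), NaOtBu (cat.), B2pin2 (0.55 equiv), MeOH, THF, 0 °C; then NaBO3·4H2O, THF/H2O, rt
Reagents that add atoms: sodium perborate, [Na+].[O-]OB=O
Why: Kinetic resolution by copper-catalysed enantioselective protoboration: borylcupration places boron at the homobenzylic C3 anti to the C2 aryl group (substrate control, 2,3-trans), the chiral bisphosphine 1,2-bis[(2R,5R)-2,5-diphenylphospholan-1-yl]ethane lets only the (S)-chromene react (catalyst control at C2), and perborate oxidation retains configuration.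

Step 9
Reactants: 20 1-[4-(benzyloxy)-2-hydroxyphenyl]ethanone; 11 3,4-bis(benzyloxy)benzaldehyde
Product: 21 (E)-1-[4-(benzyloxy)-2-hydroxyphenyl]-3-[3,4-bis(benzyloxy)phenyl]prop-2-en-1-one
Conditions: KOH (aq.), EtOH, rt
Reagents that add atoms: none
Why: Claisen–Schmidt condensation of the acetophenone enolate with the non-enolisable aldehyde gives the thermodynamically favoured (E)-chalcone.

Step 10
Reactants: 21 (E)-1-[4-(benzyloxy)-2-hydroxyphenyl]-3-[3,4-bis(benzyloxy)phenyl]prop-2-en-1-one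
Product: 23 7-(benzyloxy)-2-[3,4-bis(benzyloxy)phenyl]-2H-chromene (racemate), via allylic alcohol 22 (not isolated)
Conditions: NaBH4, CeCl3·7H2O, THF/MeOH, 0 °C; then AcOH, 40 °C
Reagents that add atoms: none
Why: Luche 1,2-reduction gives the allylic alcohol, which on mild acid ionises to an o-quinone methide/allyl cation that the phenol oxygen closes to the flav-3-ene; C2 forms as a racemate.

Step 11
Reactants: 23 7-(benzyloxy)-2-[3,4-bis(benzyloxy)phenyl]-2H-chromene (racemate)
Product: 24 (S)-7-(benzyloxy)-2-[3,4-bis(benzyloxy)phenyl]-2H-chromene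
Conditions: CuCl (cat.), (S,S)-Ph-BPE (cat.), NaOtBu (cat.), B2pin2 (0.6 equiv), MeOH, THF, 0 °C, run beyond half conversion; chromatography
Reagents that add atoms: none
Why: The same copper-catalysed kinetic-resolution protoboration with the enantiomeric ligand should consume the (R)-chromene and leave the (S)-enantiomer, which is separated from the boronate.

Step 12
Reactants: 24 (S)-7-(benzyloxy)-2-[3,4-bis(benzyloxy)phenyl]-2H-chromene
Product: 25 (2R,3S,4S)-7-(benzyloxy)-2-[3,4-bis(benzyloxy)phenyl]chromane-3,4-diol (2,3-trans-3,4-cis)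
Conditions: OsO4 (cat.), NMO, acetone/H2O, rt
Reagents that add atoms: N-methylmorpholine N-oxide, C[N+]1([O-])CCOCC1; water, O
Why: Catalytic syn-dihydroxylation by OsO4 on the alkene face opposite the C2 aryl group sets C3–OH trans to that group (substrate control); the C4–OH is lost in step 13.

Step 13
Reactants: 19 (2R,3S)-5,7-bis(benzyloxy)-2-[3,4-bis(benzyloxy)phenyl]-6-methylchroman-3-ol; 25 (2R,3S,4S)-7-(benzyloxy)-2-[3,4-bis(benzyloxy)phenyl]chromane-3,4-diol
Product: 26 (2R,3S,4S)-7-(benzyloxy)-4-{(2R,3S)-5,7-bis(benzyloxy)-2-[3,4-bis(benzyloxy)phenyl]-3-hydroxy-6-methylchroman-8-yl}-2-[3,4-bis(benzyloxy)phenyl]chroman-3-ol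
Conditions: BF3·OEt2, CH2Cl2, −40 to 0 °C, 25 added slowly to 19
Reagents that add atoms: none
Why: Biomimetic Friedel–Crafts coupling: Lewis-acid ionisation of the C4–OH (activated by the para benzyloxy group and the ortho ring oxygen) gives a flavan-4-yl cation that is attacked by C8 of 19, the only free ring carbon (C6 carries the methyl group), the arene entering anti to the C3 hydroxyl to set C4 as 3,4-trans (4S).

Step 14
Reactants: 26 the heptabenzyl ether of the target
Product: 27 (2R,3S,4S)-2-(3,4-dihydroxyphenyl)-4-[(2R,3S)-2-(3,4-dihydroxyphenyl)-3,5,7-trihydroxy-6-methylchroman-8-yl]chromane-3,7-diol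
Conditions: H2 (1 atm), Pd(OH)2/C, THF/MeOH, rt
Reagents that add atoms: none
Why: Hydrogenolysis of the seven benzyl ethers under neutral conditions should leave the interflavan bond and all five stereocentres untouched.

**Compound list**

1 | 2,4-dihydroxy-3-methylbenzaldehyde | Cc1c(O)ccc(C=O)c1O | starting material
2 | 2,4-bis(benzyloxy)-3-methylbenzaldehyde | Cc1c(OCc2ccccc2)ccc(C=O)c1OCc1ccccc1 | intermediate
3 | 2,4-bis(benzyloxy)-3-methylphenyl formate | Cc1c(OCc2ccccc2)ccc(OC=O)c1OCc1ccccc1 | intermediate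
4 | 2,4-bis(benzyloxy)-3-methylphenol | Cc1c(OCc2ccccc2)ccc(O)c1OCc1ccccc1 | intermediate
5 | 2,4-bis(benzyloxy)-3-methylphenyl N-isopropylcarbamate | Cc1c(OCc2ccccc2)ccc(OC(=O)NC(C)C)c1OCc1ccccc1 | intermediate
6 | 2,4-bis(benzyloxy)-3-methylphenyl N-isopropyl-N-(trimethylsilyl)carbamate | Cc1c(OCc2ccccc2)ccc(OC(=O)N(C(C)C)[Si](C)(C)C)c1OCc1ccccc1 | intermediate
7 | 2,4-bis(benzyloxy)-3-methyl-6-(trimethylsilyl)phenyl N-isopropyl-N-(trimethylsilyl)carbamate | Cc1c(OCc2ccccc2)cc([Si](C)(C)C)c(OC(=O)N(C(C)C)[Si](C)(C)C)c1OCc1ccccc1 | intermediate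
8 | 2,4-bis(benzyloxy)-3-methyl-6-(trimethylsilyl)phenyl N-isopropylcarbamate | Cc1c(OCc2ccccc2)cc([Si](C)(C)C)c(OC(=O)NC(C)C)c1OCc1ccccc1 | intermediate
9 | 1,8-diazabicyclo[5.4.0]undec-7-enium 2,4-bis(benzyloxy)-3-methyl-6-(trimethylsilyl)phenoxide | Cc1c(OCc2ccccc2)cc([Si](C)(C)C)c([O-])c1OCc1ccccc1.C1CCC2=[NH+]CCCN2CC1 | intermediate
10 | 2,4-bis(benzyloxy)-3-methyl-6-(trimethylsilyl)phenyl trifluoromethanesulfonate | Cc1c(OCc2ccccc2)cc([Si](C)(C)C)c(OS(=O)(=O)C(F)(F)F)c1OCc1ccccc1 | intermediate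
11 | 3,4-bis(benzyloxy)benzaldehyde | O=Cc1ccc(OCc2ccccc2)c(OCc2ccccc2)c1 | starting material
12 | (triphenylphosphoranylidene)acetaldehyde | O=CC=P(c1ccccc1)(c1ccccc1)c1ccccc1 | starting material
13 | (E)-3-[3,4-bis(benzyloxy)phenyl]prop-2-enal | O=C/C=C/c1ccc(OCc2ccccc2)c(OCc2ccccc2)c1 | intermediate
14 | 3,5-bis(benzyloxy)-4-methylbenzyne (1,2-didehydrobenzene; the benzyloxy group at C3 flanks the triple bond, C6 carries H) | CC1=C(OCc2ccccc2)C#CC=C1OCc1ccccc1 | intermediate
15 | 3,5-bis(benzyloxy)-2-{(E)-2-[3,4-bis(benzyloxy)phenyl]ethenyl}-4-methyl-2H-benzo[b]oxete (racemic) | Cc1c(OCc2ccccc2)cc2OC(/C=C/c3ccc(OCc4ccccc4)c(OCc4ccccc4)c3)c2c1OCc1ccccc1 | intermediate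
16 | 3,5-bis(benzyloxy)-6-{(E)-3-[3,4-bis(benzyloxy)phenyl]prop-2-en-1-ylidene}-4-methylcyclohexa-2,4-dien-1-one (o-quinone methide) | CC1=C(OCc2ccccc2)C(=C/C=C/c2ccc(OCc3ccccc3)c(OCc3ccccc3)c2)C(=O)C=C1OCc1ccccc1 | intermediate
17 | 5,7-bis(benzyloxy)-2-[3,4-bis(benzyloxy)phenyl]-6-methyl-2H-chromene (racemate) | Cc1c(OCc2ccccc2)cc2OC(c3ccc(OCc4ccccc4)c(OCc4ccccc4)c3)C=Cc2c1OCc1ccccc1 | intermediate
18 | (2S,3S)-5,7-bis(benzyloxy)-2-[3,4-bis(benzyloxy)phenyl]-6-methyl-3-(4,4,5,5-tetramethyl-1,3,2-dioxaborolan-2-yl)chromane (2,3-trans) | Cc1c(OCc2ccccc2)cc2O[C@H](c3ccc(OCc4ccccc4)c(OCc4ccccc4)c3)[C@@H](B3OC(C)(C)C(C)(C)O3)Cc2c1OCc1ccccc1 | intermediate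
19 | (2R,3S)-5,7-bis(benzyloxy)-2-[3,4-bis(benzyloxy)phenyl]-6-methylchroman-3-ol (2,3-trans) | Cc1c(OCc2ccccc2)cc2O[C@H](c3ccc(OCc4ccccc4)c(OCc4ccccc4)c3)[C@@H](O)Cc2c1OCc1ccccc1 | intermediate
20 | 1-[4-(benzyloxy)-2-hydroxyphenyl]ethanone | CC(=O)c1ccc(OCc2ccccc2)cc1O | starting material
21 | (E)-1-[4-(benzyloxy)-2-hydroxyphenyl]-3-[3,4-bis(benzyloxy)phenyl]prop-2-en-1-one | O=C(/C=C/c1ccc(OCc2ccccc2)c(OCc2ccccc2)c1)c1ccc(OCc2ccccc2)cc1O | intermediate
22 | (E)-1-[4-(benzyloxy)-2-hydroxyphenyl]-3-[3,4-bis(benzyloxy)phenyl]prop-2-en-1-ol (racemate) | OC(/C=C/c1ccc(OCc2ccccc2)c(OCc2ccccc2)c1)c1ccc(OCc2ccccc2)cc1O | intermediate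
23 | 7-(benzyloxy)-2-[3,4-bis(benzyloxy)phenyl]-2H-chromene (racemate) | c1ccccc1COc1ccc2c(c1)OC(c1ccc(OCc3ccccc3)c(OCc3ccccc3)c1)C=C2 | intermediate
24 | (S)-7-(benzyloxy)-2-[3,4-bis(benzyloxy)phenyl]-2H-chromene | c1ccccc1COc1ccc2c(c1)O[C@H](c1ccc(OCc3ccccc3)c(OCc3ccccc3)c1)C=C2 | intermediate
25 | (2R,3S,4S)-7-(benzyloxy)-2-[3,4-bis(benzyloxy)phenyl]chromane-3,4-diol (2,3-trans-3,4-cis) | c1ccccc1COc1ccc2c(c1)O[C@H](c1ccc(OCc3ccccc3)c(OCc3ccccc3)c1)[C@@H](O)[C@H]2O | intermediate
26 | (2R,3S,4S)-7-(benzyloxy)-4-{(2R,3S)-5,7-bis(benzyloxy)-2-[3,4-bis(benzyloxy)phenyl]-3-hydroxy-6-methylchroman-8-yl}-2-[3,4-bis(benzyloxy)phenyl]chroman-3-ol | Cc1c(OCc5ccccc5)c2c(c([C@@H]3c4ccc(OCc5ccccc5)cc4O[C@H](c4ccc(OCc5ccccc5)c(OCc5ccccc5)c4)[C@H]3O)c1OCc1ccccc1)O[C@H](c1ccc(OCc3ccccc3)c(OCc3ccccc3)c1)[C@@H](O)C2 | intermediate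
27 | (2R,3S,4S)-2-(3,4-dihydroxyphenyl)-4-[(2R,3S)-2-(3,4-dihydroxyphenyl)-3,5,7-trihydroxy-6-methylchroman-8-yl]chromane-3,7-diol (fisetinidol-(4α→8)-6-methylcatechin) | Cc1c(O)c2c(c([C@@H]3c4ccc(O)cc4O[C@H](c4ccc(O)c(O)c4)[C@H]3O)c1O)O[C@H](c1ccc(O)c(O)c1)[C@@H](O)C2 | target

**Step count and risks**

Total step count: 14. Longest linear sequence: 9 steps (steps 1, 2, 3, 4, 5, 7, 8, 13, 14).

Steps most likely to fail:

1. Step 7. The o-quinone methide may be intercepted by a second aryne, or the aryne may add to the styrenyl part of the enal, before the electrocyclisation takes place. The fallback separates bond formation at the aryne from ring closure and sets out from 10. Fluoride-induced aryne generation in DMF as solvent, with formal insertion into the formamide C=O and aqueous hydrolysis, should give 2,4-bis(benzyloxy)-6-hydroxy-3-methylbenzaldehyde F1 with the same regiochemistry. Claisen–Schmidt condensation of F1 with commercial 1-[3,4-bis(benzyloxy)phenyl]ethanone (KOH, EtOH) would give (E)-3-[2,4-bis(benzyloxy)-6-hydroxy-3-methylphenyl]-1-[3,4-bis(benzyloxy)phenyl]prop-2-en-1-one F2. Luche reduction (NaBH4, CeCl3·7H2O) to the allylic alcohol (E)-3-[2,4-bis(benzyloxy)-6-hydroxy-3-methylphenyl]-1-[3,4-bis(benzyloxy)phenyl]prop-2-en-1-ol F3 and acid-induced cyclodehydration (AcOH) comes back to the route at 17.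

2. Step 8. The catalyst may discriminate poorly between the two enantiomers of the chromene, or borylcupration may occur on the face syn to the aryl group. The fallback sets out from 17 and replaces catalyst control by a classical resolution. Hydroboration with BH3·SMe2 and oxidation (H2O2, NaOH) should give racemic trans-5,7-bis(benzyloxy)-2-[3,4-bis(benzyloxy)phenyl]-6-methylchroman-3-ol F4. Steglich esterification with (S)-O-acetylmandelic acid (DCC, DMAP) gives the diastereomeric esters, the (2R,3S)-chromanyl (S)-O-acetylmandelate F5 and the (2S,3R)-chromanyl (S)-O-acetylmandelate F6, which are separated by chromatography or crystallisation. Saponification of F5 (LiOH, THF/H2O) comes back to the route at 19.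

3. Step 13. The arene may attack the C4 cation from the face syn to the C3 hydroxyl, and O-alkylation or self-condensation of the cation may compete. The fallback sets out from 25 and uses neighbouring-group participation. Acetylation (Ac2O, pyridine, DMAP) gives the 3,4-di-O-acetate of 25, F7. Its TMSOTf-promoted coupling with 19 (CH2Cl2, −78 °C) should proceed through a C3-acetoxonium ion that blocks the face of the C3 oxygen, so that the arene enters trans and gives the upper-unit 3-O-acetate of 26, F8. Methanolysis (K2CO3, MeOH) comes back to the route at 26.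

**Further compounds**

F1 | step 7 | 2,4-bis(benzyloxy)-6-hydroxy-3-methylbenzaldehyde | Cc1c(OCc2ccccc2)cc(O)c(C=O)c1OCc1ccccc1
F2 | step 7 | (E)-3-[2,4-bis(benzyloxy)-6-hydroxy-3-methylphenyl]-1-[3,4-bis(benzyloxy)phenyl]prop-2-en-1-one | Cc1c(OCc2ccccc2)cc(O)c(/C=C/C(=O)c2ccc(OCc3ccccc3)c(OCc3ccccc3)c2)c1OCc1ccccc1
F3 | step 7 | (E)-3-[2,4-bis(benzyloxy)-6-hydroxy-3-methylphenyl]-1-[3,4-bis(benzyloxy)phenyl]prop-2-en-1-ol (racemate) | Cc1c(OCc2ccccc2)cc(O)c(/C=C/C(O)c2ccc(OCc3ccccc3)c(OCc3ccccc3)c2)c1OCc1ccccc1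
F4 | step 8 | trans-5,7-bis(benzyloxy)-2-[3,4-bis(benzyloxy)phenyl]-6-methylchroman-3-ol (racemate, both enantiomers written) | Cc1c(OCc2ccccc2)cc2O[C@H](c3ccc(OCc4ccccc4)c(OCc4ccccc4)c3)[C@@H](O)Cc2c1OCc1ccccc1.Cc1c(OCc2ccccc2)cc2O[C@@H](c3ccc(OCc4ccccc4)c(OCc4ccccc4)c3)[C@H](O)Cc2c1OCc1ccccc1
F5 | step 8 | (2R,3S)-5,7-bis(benzyloxy)-2-[3,4-bis(benzyloxy)phenyl]-6-methylchroman-3-yl (S)-2-acetoxy-2-phenylacetate | Cc1c(OCc2ccccc2)cc2O[C@H](c3ccc(OCc4ccccc4)c(OCc4ccccc4)c3)[C@@H](OC(=O)[C@@H](OC(C)=O)c3ccccc3)Cc2c1OCc1ccccc1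
F6 | step 8 | (2S,3R)-5,7-bis(benzyloxy)-2-[3,4-bis(benzyloxy)phenyl]-6-methylchroman-3-yl (S)-2-acetoxy-2-phenylacetate | Cc1c(OCc2ccccc2)cc2O[C@@H](c3ccc(OCc4ccccc4)c(OCc4ccccc4)c3)[C@H](OC(=O)[C@@H](OC(C)=O)c3ccccc3)Cc2c1OCc1ccccc1
F7 | step 13 | 3,4-di-O-acetate of 25 (2,3-trans-3,4-cis, configuration of 25 unchanged) | c1ccccc1COc1ccc2c(c1)O[C@H](c1ccc(OCc3ccccc3)c(OCc3ccccc3)c1)[C@@H](OC(C)=O)[C@H]2OC(C)=O
F8 | step 13 | upper-unit 3-O-acetate of 26 (configuration of 26) | Cc1c(OCc5ccccc5)c2c(c([C@@H]3c4ccc(OCc5ccccc5)cc4O[C@H](c4ccc(OCc5ccccc5)c(OCc5ccccc5)c4)[C@H]3OC(C)=O)c1OCc1ccccc1)O[C@H](c1ccc(OCc3ccccc3)c(OCc3ccccc3)c1)[C@@H](O)C2
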